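The target SMILES is read as the (3R,4R)-trans lactone. All lactones below are numbered O1, C2(=O), C3, C4, C5.

## Analysis of the target

- Compound 21 is a dibenzylbutyrolactone lignan, C20H22O6. It has one γ-butyrolactone ring (O1, C2(=O), C3, C4, C5) and no other ring apart from the two arenes.
- C3 carries a 4-hydroxy-3-methoxybenzyl arm and C4 a 3-hydroxy-4-methoxybenzyl arm. The arms are constitutional isomers, so an intermediate in which C2 and C5 reach the same oxidation level would lose the information on which arm sits next to the carbonyl.
- The only stereocentres are the vicinal C3 and C4. Both are R, and the arms are trans on the ring.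
- C3 is α to the carbonyl and can be equilibrated, with trans as the more stable arrangement. C4 is fixed in the lactone and therefore holds the absolute configuration of the molecule.
- The sensitive features are the two free phenols (acidic, easily oxidised), the lactone, and the electron-rich arenes. The arenes can cyclise onto a cationic centre generated at a benzylic carbon or at C5.
- The difficulty lies in C4. It is a methine with three carbon substituents of similar size (C3, C5, CH2Ar) and no heteroatom that could direct a reagent.
- The strategy rests on C3 and C4 being the α and β carbons of the corresponding but-2-en-4-olide, so C4 can accept a nucleophile and C3 then an electrophile. C5, the only ring carbon without a carbon substituent, can hold a removable alkoxy stereocontroller at the acetal level.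

## Retrosynthetic reasoning

**21 to 20.** The last operation should only uncover the phenols, so the two O–H bonds of 21 are traced back to the O–benzyl bonds of dibenzyl ether 20. Free phenols would quench every carbanion of the route. Benzyl ethers tolerate organolithium, hydride and alkali, and both leave together in one neutral step that touches neither the lactone nor C3.

**20 to 17.** The C5 methylene of 20 is traced back to an acetal carbon. One C5–H bond is exchanged for the C5–O bond to the l-menthyl group in 17. The cut is placed at C5 because it is the direct neighbour of C4 and carries no carbon substituent of its own.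

- In the forward direction alkali opens the acylal and (−)-menthol 4 leaves.
- Aldehyde carboxylate 18 must be reduced to hydroxy carboxylate 19 before its C4–H is exchanged.
- Acid then closes 19 to 20.
- C2 stays at the acid level while C5 passes through the aldehyde level. The two ends are therefore never equivalent, and the carbonyl stays next to the 4-oxygenated arm.

**17 to 16.** The benzylic CH2 of the C4 arm in 17 is traced back to the dithiane carbon of 16, exchanging two C–H bonds for two C–S bonds. This inverts the polarity of an aldehyde carbon, so the arm can be delivered as a nucleophile. The carbanion becomes soft enough for 1,4-addition and bulky enough to steer the next bond formation. The forward step is a reductive desulfurisation that must spare the benzyl ethers and the acylal.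

**16 to 6, 9 and 13.** Adduct 16 is cut at the two exocyclic bonds C4–C(benzylic) and C3–CH2Ar.

- The cuts give furanone 6, dithiane 9 (used as carbanion 14) and bromide 13.
- They fall exactly at the two stereocentres and divide the molecule into three pieces of comparable size.
- The ring stays intact, so no cyclisation is needed.
- The forward reaction must add 14 to C4 anti to the C5 alkoxy group.
- It must then alkylate enolate 15 at C3 anti to the new C4 substituent. This is a relay C5 → C4 → C3 in one flask.

**6 to 1 and 4.** Furanone 6 is cut at the exocyclic C5–O bond into hydroxyfuranone 3 and (−)-menthol 4. The acetalisation gives the epimer mixture 5. The menthyl group makes the two C5 epimers diastereomeric, so 6 is obtained by crystallisation. Compound 3 goes back to furfural 1 by dye-sensitised photo-oxygenation through endoperoxide 2, with loss of the formyl carbon.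

**9 to 7.** Dithiane 9 is cut at its two C–S bonds to aldehyde 8, and 8 at the O–benzyl bond to isovanillin 7. The substitution pattern of the C4 arm is bought, not made.

**13 to 10.** Bromide 13 is traced through alcohol 12 and aldehyde 11 to vanillin 10. These are functional-group changes at one carbon plus the same O-benzylation, and they deliver the C3 arm with its pattern already in place.

## Alternatives that were turned down

**Alternative 1:**

- **Disconnection.** The route runs through the (R,E)-α-benzylidene lactone A1. Its O1–C2 and C2–C3 bonds are cut so that C2 leaves as a one-carbon carbonyl unit. What remains is the (R)-homopropargylic alcohol A2.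
- **Forward key step.** A palladium-catalysed cyclocarbonylation of A2 links the hydroxyl oxygen and the near alkyne carbon through the inserted carbonyl. Syn addition across the triple bond places the aryl group trans to the carbonyl.
- **For it.** The ring and C2 arise in one catalytic step. A2 is modular, because the aryl group can come from a Sonogashira coupling. Only one stereocentre has to be secured. A final hydrogenation could saturate the alkene and free both phenols at once.
- **Where it is stronger.** It wins on end-game economy, with one operation against three, and it needs no sulfur.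
- **Against it.**
  - C3 is not set in the key step. Hydrogenation of A1 takes place on the face away from the C4 arm, which pushes the new C3 arm cis to it. A base equilibration must follow and stops at the thermodynamic composition.
  - The regiochemistry of the palladium addition to an aryl–alkyl alkyne is not secured by the substrate.
  - Cycloisomerisation of the alcohol onto the alkyne competes.
  - The carbinyl-branched stereocentre of A2 has no chiral-pool source and needs its own multistep asymmetric preparation.
- **What the chosen strategy offers instead.** It creates both centres under kinetic substrate control in one step from a crystalline, cheap controller, and the trans relation is obtained directly.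

**Alternative 2:**

- **Disconnection.** The bonds C4–C5 and C3–CH2Ar are cut in the open-chain imide A3, with C5 introduced as a hydroxymethyl-anion equivalent.
- **Forward key step.** The silylmethyl Grignard reagent A5 adds, with a monovalent copper salt, to the β-carbon of enoyl imide A4. The chelated enolate is benzylated by 13. Tamao–Fleming oxidation and lactonisation with loss of the auxiliary would follow.
- **For it.** It uses the same three-component logic as the chosen plan. The auxiliary is commercial and recoverable, and its phenyl group gives a strong facial bias at C4.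
- **Where it is stronger.** No desulfurisation is needed and the last catalyst cannot be poisoned.
- **Against it.**
  - The γ-CH2 of A4 is both allylic and benzylic, so deconjugation into the styrene isomer threatens its preparation and its use with basic organometallics.
  - The enolate face open to 13 is dictated by the auxiliary and not by C4. It gives C3 with the configuration opposite to the target, so the lactone would close cis and need epimerisation.
  - Magnesium or copper imide enolates are weak nucleophiles, so the in-flask benzylation is likely to lose against protonation.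
- **Comparison.** Oxidation, ring closure, epimerisation and hydrogenolysis after the key step are no shorter than the chosen end game. In the chosen strategy each new centre is controlled by its ring neighbour, so both come out correct without a correction step.

**Alternative 3:**

- **Disconnection.** The aryl–CH2 bond of the C4 arm and the C3–CH2Ar bond are cut in the lactone ester A6. This leads to the (1S,5R)-cyclopropane-fused lactone ester A7, the aryl Grignard reagent A8 and 13. A7 comes in one operation from a malonic ester and (R)-epichlorohydrin A9.
- **Forward key step.** The cuprate made from A8 opens the doubly activated cyclopropane of A7 at its CH2. The released lactone–ester enolate is benzylated in the same pot. Krapcho dealkoxycarbonylation and hydrogenolysis would finish the synthesis.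
- **For it.** C4 is bought from the chiral pool and never touched, and no auxiliary has to be attached or removed.
- **Where it is stronger.** The longest sequence is at least as short as the chosen one, probably one step shorter, so it leads on step count and atom economy.
- **Against it.**
  - Homoconjugate opening by aryl cuprates is slow, wastes aryl groups, and can be accompanied by attack at the ring methine with ring enlargement.
  - The quaternary C3 built in the key step is destroyed again. C3 is finally set by protonation at high temperature, which is thermodynamic and not kinetic control.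
  - A7 is formed from A9 by two competing pathways: attack at the epoxide first or at the chloride first. They lead to opposite enantiomers, so its enantiopurity is not guaranteed, and A7 offers no diastereomeric handle for upgrading.
- **What the chosen strategy offers instead.** Every chiral intermediate up to 17 carries the menthyl group. A stereochemical leak therefore shows up as a separable diastereomer, which matters when a single enantiomer is required.

Key step: step 8

**Remarks on the chemistry.**
- "l-Menthyl" means the (1R,2S,5R)-2-isopropyl-5-methylcyclohexyl group throughout.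
- Hemiacetal carbons that epimerise freely (C5 of 3 and of F8) are left without a descriptor.

## Steps

Step 1
Reactants: 1 furfural
Product: 3 5-hydroxyfuran-2(5H)-one, via furfural endoperoxide 2 (not isolated)
Conditions: O2, hν (visible), methylene blue (cat.), MeOH, 0–20 °C
Reagents that add atoms: dioxygen, O=O
Why: Dye-sensitised singlet-oxygen [4+2] cycloaddition to the furan gives endoperoxide 2; methanol adds to the formyl group and the following fragmentation breaks the ring–CHO and O–O bonds, leaving the γ-hydroxybutenolide. This is the standard photo-oxygenation of furfural, and 3 is a racemic, freely epimerising hemiacetal, so no stereochemistry is at stake.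

Step 2
Reactants: 3 5-hydroxyfuran-2(5H)-one; 4 (−)-menthol
Product: 6 (5R)-5-(l-menthyloxy)furan-2(5H)-one, via C5-epimer mixture 5 (not isolated)
Conditions: p-TsOH·H2O (cat.), toluene, reflux, Dean–Stark; crystallisation from petroleum ether, −20 °C; mother liquor re-equilibrated with p-TsOH (cat.) and crystallised again
Reagents that add atoms: none
Why: Acid-catalysed acetalisation of the pseudo-acid hydroxyl with azeotropic removal of water gives both C5 epimers 5, which are diastereomers because of the menthyl group; the (5R) epimer is the one expected to crystallise. Acid equilibrates C5, so the mother liquor can be recycled, and the C5 centre is set by crystallisation and not by kinetic selectivity.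

Step 3
Reactants: 7 isovanillin
Product: 8 3-benzyloxy-4-methoxybenzaldehyde
Conditions: BnBr, K2CO3, DMF, 60 °C
Reagents that add atoms: benzyl bromide, BrCc1ccccc1
Why: Williamson ether synthesis on the only acidic OH; the aldehyde is inert to carbonate.

Step 4
Reactants: 8 3-benzyloxy-4-methoxybenzaldehyde
Product: 9 2-(3-benzyloxy-4-methoxyphenyl)-1,3-dithiane
Conditions: HS(CH2)3SH, BF3·OEt2 (cat.), CH2Cl2, 0 °C → rt
Reagents that add atoms: propane-1,3-dithiol, SCCCS
Why: Lewis-acid-catalysed thioacetalisation of an aromatic aldehyde; aryl benzyl and methyl ethers survive catalytic BF3·OEt2 at this temperature.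

Step 5
Reactants: 10 vanillin
Product: 11 4-benzyloxy-3-methoxybenzaldehyde
Conditions: BnBr, K2CO3, DMF, 60 °C
Reagents that add atoms: benzyl bromide, BrCc1ccccc1
Why: Williamson ether synthesis, as in step 3.

Step 6
Reactants: 11 4-benzyloxy-3-methoxybenzaldehyde
Product: 12 (4-benzyloxy-3-methoxyphenyl)methanol
Conditions: NaBH4, MeOH/THF, 0 °C
Reagents that add atoms: none
Why: Borohydride reduction of an aromatic aldehyde; no other reducible group is present.

Step 7
Reactants: 12 (4-benzyloxy-3-methoxyphenyl)methanol
Product: 13 4-benzyloxy-3-methoxybenzyl bromide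
Conditions: PBr3, Et2O, 0 °C; used at once
Reagents that add atoms: phosphorus tribromide, BrP(Br)Br
Why: Bromination of a benzylic alcohol through its phosphite ester with displacement by bromide. The electron-rich bromide is reactive and prone to self-condensation, so it is made immediately before step 8.

Step 8
Reactants: 9 2-(3-benzyloxy-4-methoxyphenyl)-1,3-dithiane; 6 (5R)-5-(l-menthyloxy)furan-2(5H)-one; 13 4-benzyloxy-3-methoxybenzyl bromide
Product: 16 (3R,4R,5R)-3-(4-benzyloxy-3-methoxybenzyl)-4-[2-(3-benzyloxy-4-methoxyphenyl)-1,3-dithian-2-yl]-5-(l-menthyloxy)dihydrofuran-2(3H)-one, via 2-lithiodithiane 14 (not isolated), via lithium lactone enolate 15 (not isolated)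
Conditions: 9, n-BuLi, THF, −78 → −20 °C; 6, THF, −78 °C; 13, DMPU, −78 → −20 °C; aq NH4Cl
Reagents that add atoms: none
Why: n-BuLi removes the C2–H of dithiane 9, the sulfur-stabilised benzylic carbanion 14 adds in a Michael sense to C4 of 6, and the lithium enolate 15 then displaces bromide from 13 in an SN2 step at C3, so that the C4–C(benzylic) and C3–CH2Ar bonds are made in one flask. The closest known reaction type is the tandem conjugate addition–enolate alkylation of lithiated aryl dithioacetals on but-2-en-4-olides and 5-alkoxyfuran-2(5H)-ones, a standard entry to dibenzylbutyrolactones. No ring is closed, since the lactone is already present in 6. C4 is controlled by C5: the butenolide is flat, the menthyloxy group covers one face and the bulky carbanion enters from the other, which gives the 4,5-trans relation and, from the (5R) acetal, the 4R centre. C3 is controlled by C4: the fully substituted dithianyl group shields its own face of the planar enolate, 13 approaches anti to it, and the 3,4-trans (3R) centre results. 1,4- over 1,2-addition is secured by the delocalised, soft and bulky character of 14 at low temperature. C- over O-alkylation and single alkylation are secured by the soft, very reactive benzylic bromide, the DMPU-loosened enolate and the crowding around the remaining C3–H of 16. The temperature is held at or below −20 °C because the addition is reversible and 14 would otherwise be benzylated directly.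

Step 9
Reactants: 16 (3R,4R,5R)-3-(4-benzyloxy-3-methoxybenzyl)-4-[2-(3-benzyloxy-4-methoxyphenyl)-1,3-dithian-2-yl]-5-(l-menthyloxy)dihydrofuran-2(3H)-one
Product: 17 (3R,4R,5R)-3-(4-benzyloxy-3-methoxybenzyl)-4-(3-benzyloxy-4-methoxybenzyl)-5-(l-menthyloxy)dihydrofuran-2(3H)-one
Conditions: NiCl2·6H2O, NaBH4, MeOH/THF, 0 °C → rt; filtration through Celite
Reagents that add atoms: none
Why: Reductive desulfurisation with nickel boride Ni2B formed in the flask turns the benzylic dithioacetal carbon into CH2. This mild nickel reagent should leave aryl benzyl ethers, the lactone and the acetal intact, and no stereocentre takes part.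

Step 10
Reactants: 17 (3R,4R,5R)-3-(4-benzyloxy-3-methoxybenzyl)-4-(3-benzyloxy-4-methoxybenzyl)-5-(l-menthyloxy)dihydrofuran-2(3H)-one
Product: 20 (3R,4R)-3-(4-benzyloxy-3-methoxybenzyl)-4-(3-benzyloxy-4-methoxybenzyl)dihydrofuran-2(3H)-one, via aldehyde carboxylate 18 (not isolated), via hydroxy carboxylate 19 (not isolated)
Conditions: NaBH4 (charged first), then KOH, EtOH/H2O, 0 °C → rt; then 2 M HCl to pH 1–2, rt
Reagents that add atoms: potassium hydroxide, [K+].[OH-] (supplies K and one carboxylate oxygen of 18 and 19; one carboxyl oxygen leaves again as water on ring closure)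
Why: Saponification of the acylal opens the ring, the hemiacetal loses menthoxide, and aldehyde 18 is reduced at once by the borohydride already present to 19, which lactonises on acidification (hydrolysis–reduction–relactonisation of a pseudo-ester). C2 stays at the acid level throughout, so the carbonyl remains next to the C3 arm. The carboxylate protects C3 from enolisation, and fast hydride capture protects C4.

Step 11
Reactants: 20 (3R,4R)-3-(4-benzyloxy-3-methoxybenzyl)-4-(3-benzyloxy-4-methoxybenzyl)dihydrofuran-2(3H)-one
Product: 21 (3R,4R)-3-(4-hydroxy-3-methoxybenzyl)-4-(3-hydroxy-4-methoxybenzyl)dihydrofuran-2(3H)-one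
Conditions: H2 (1 atm), 10% Pd/C, EtOAc/EtOH, rt
Reagents that add atoms: none
Why: Catalytic hydrogenolysis of both aryl benzyl ethers under neutral conditions. The lactone, the methyl ethers and the C–C benzylic positions are inert, and C3 is not exposed to base.

## Compound list

1 | furfural (furan-2-carbaldehyde) | O=Cc1ccco1 | starting material
2 | furfural endoperoxide, 2,3,7-trioxabicyclo[2.2.1]hept-5-ene-1-carbaldehyde (racemic) | O=CC12OOC(C=C1)O2 | intermediate
3 | 5-hydroxyfuran-2(5H)-one (racemic, labile hemiacetal) | O=C1C=CC(O)O1 | intermediate
4 | (−)-menthol, (1R,2S,5R)-2-isopropyl-5-methylcyclohexan-1-ol | CC(C)[C@@H]1CC[C@@H](C)C[C@H]1O | starting material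
5 | 5-(l-menthyloxy)furan-2(5H)-one, mixture of C5 epimers | O=C1C=CC(O[C@@H]2C[C@H](C)CC[C@H]2C(C)C)O1 | intermediate
6 | (5R)-5-(l-menthyloxy)furan-2(5H)-one | O=C1C=C[C@H](O[C@@H]2C[C@H](C)CC[C@H]2C(C)C)O1 | intermediate
7 | isovanillin (3-hydroxy-4-methoxybenzaldehyde) | COc1ccc(C=O)cc1O | starting material
8 | 3-benzyloxy-4-methoxybenzaldehyde | COc1ccc(C=O)cc1OCc1ccccc1 | intermediate
9 | 2-(3-benzyloxy-4-methoxyphenyl)-1,3-dithiane | COc1ccc(C2SCCCS2)cc1OCc1ccccc1 | intermediate
10 | vanillin (4-hydroxy-3-methoxybenzaldehyde) | COc1cc(C=O)ccc1O | starting material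
11 | 4-benzyloxy-3-methoxybenzaldehyde | COc1cc(C=O)ccc1OCc1ccccc1 | intermediate
12 | (4-benzyloxy-3-methoxyphenyl)methanol | COc1cc(CO)ccc1OCc1ccccc1 | intermediate
13 | 4-benzyloxy-3-methoxybenzyl bromide | COc1cc(CBr)ccc1OCc1ccccc1 | intermediate
14 | 2-lithio-2-(3-benzyloxy-4-methoxyphenyl)-1,3-dithiane | COc1ccc(cc1OCc1ccccc1)C1([Li])SCCCS1 | intermediate
15 | lithium enolate of (4R,5R)-4-[2-(3-benzyloxy-4-methoxyphenyl)-1,3-dithian-2-yl]-5-(l-menthyloxy)dihydrofuran-2(3H)-one | COc1ccc(cc1OCc1ccccc1)C1(SCCCS1)[C@H]1[C@H](O[C@@H]2C[C@H](C)CC[C@H]2C(C)C)OC(O[Li])=C1 | intermediate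
16 | (3R,4R,5R)-3-(4-benzyloxy-3-methoxybenzyl)-4-[2-(3-benzyloxy-4-methoxyphenyl)-1,3-dithian-2-yl]-5-(l-menthyloxy)dihydrofuran-2(3H)-one (3,4-trans, 4,5-trans) | COc1ccc(cc1OCc1ccccc1)C1(SCCCS1)[C@H]1[C@H](O[C@@H]2C[C@H](C)CC[C@H]2C(C)C)OC(=O)[C@@H]1Cc1ccc(OCc2ccccc2)c(OC)c1 | intermediate
17 | (3R,4R,5R)-3-(4-benzyloxy-3-methoxybenzyl)-4-(3-benzyloxy-4-methoxybenzyl)-5-(l-menthyloxy)dihydrofuran-2(3H)-one | COc1ccc(cc1OCc1ccccc1)C[C@H]1[C@H](O[C@@H]2C[C@H](C)CC[C@H]2C(C)C)OC(=O)[C@@H]1Cc1ccc(OCc2ccccc2)c(OC)c1 | intermediate
18 | potassium (2R,3R)-2-(4-benzyloxy-3-methoxybenzyl)-3-(3-benzyloxy-4-methoxybenzyl)-4-oxobutanoate | COc1ccc(C[C@@H](C=O)[C@@H](Cc2ccc(OCc3ccccc3)c(OC)c2)C(=O)[O-])cc1OCc1ccccc1.[K+] | intermediate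
19 | potassium (2R,3R)-2-(4-benzyloxy-3-methoxybenzyl)-3-(3-benzyloxy-4-methoxybenzyl)-4-hydroxybutanoate | COc1ccc(C[C@@H](CO)[C@@H](Cc2ccc(OCc3ccccc3)c(OC)c2)C(=O)[O-])cc1OCc1ccccc1.[K+] | intermediate
20 | (3R,4R)-3-(4-benzyloxy-3-methoxybenzyl)-4-(3-benzyloxy-4-methoxybenzyl)dihydrofuran-2(3H)-one | COc1ccc(C[C@H]2COC(=O)[C@@H]2Cc2ccc(OCc3ccccc3)c(OC)c2)cc1OCc1ccccc1 | intermediate
21 | (3R,4R)-3-(4-hydroxy-3-methoxybenzyl)-4-(3-hydroxy-4-methoxybenzyl)dihydrofuran-2(3H)-one (CNP0309867.1) | COc1ccc(C[C@H]2COC(=O)[C@@H]2Cc2ccc(O)c(OC)c2)cc1O | target

## Step count and risks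

**Total step count:** 11.

**Longest linear sequence:** 7 steps (steps 5, 6, 7, 8, 9, 10, 11, from 10 to 21). The branches from 1 and from 7 each reach 21 in 6 steps. Compounds 8, 11 and 12 are also catalogue items, and buying them would remove steps 3, 5 and 6.

### Least certain steps

**Step 8 (key step).**
- **What may go wrong.** The benzylation of the crowded enolate 15 may be slower than hoped. On warming, the conjugate addition would then revert and the carbanion would be benzylated at the dithiane carbon, or proton exchange between product and enolate would set in. Deprotonation of 6 at C5 by 14 instead of addition would also erase the controlling centre.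
- **Fallback.** The tandem process is taken apart and sulfur is removed before the second C–C bond is made.
  - Starting from 9 and 6, the addition is run as in step 8, but 15 is quenched at −78 °C with acetic acid. This gives (4R,5R)-4-[2-(3-benzyloxy-4-methoxyphenyl)-1,3-dithian-2-yl]-5-(l-menthyloxy)dihydrofuran-2(3H)-one F1.
  - Desulfurisation with Ni2B as in step 9 gives (4R,5R)-4-(3-benzyloxy-4-methoxybenzyl)-5-(l-menthyloxy)dihydrofuran-2(3H)-one F2.
  - LiN(i-Pr)2 in THF at −78 °C converts F2 into the lithium enolate of this lactone F3.
  - F3 is alkylated by 13 anti to the C4 arm, in the classical manner of β-benzylbutyrolactone enolates. The sequence rejoins the route at 17.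
- **Why it helps.** After desulfurisation the C4 substituent can no longer leave as a stabilised carbanion, so reversal is excluded. Any cis material is corrected by base equilibration at C3.

**Step 9.**
- **What may go wrong.** C–S cleavage may be incomplete at the fully substituted, neopentyl-like dithiane carbon. Pushing the reaction with more reagent invites partial loss of benzyl ethers or attack of borohydride and methoxide on the acylal.
- **Fallback.** The sulfur carrier is changed to one with more easily cleaved, acyclic aryl–sulfur groups.
  - Starting from 8, thiophenol and catalytic BF3·OEt2 give 2-benzyloxy-4-[bis(phenylsulfanyl)methyl]-1-methoxybenzene F4.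
  - n-BuLi converts F4 into its lithio derivative F5.
  - F5 adds to 6 to give the corresponding lithium lactone enolate F6.
  - 13 traps F6 as (3R,4R,5R)-3-(4-benzyloxy-3-methoxybenzyl)-4-[(3-benzyloxy-4-methoxyphenyl)bis(phenylsulfanyl)methyl]-5-(l-menthyloxy)dihydrofuran-2(3H)-one F7.
  - Mild Ni2B treatment of F7 rejoins the route at 17.
- **Why it helps.** Lithiated bis(arylthio)acetals are equally established donors in tandem additions to butenolides, and the same C5 → C4 → C3 relay applies.

**Step 10.**
- **What may go wrong.** The transient aldehyde 18 may epimerise at C4 in the alkaline medium before hydride capture, which would damage the centre that carries the absolute configuration. Incomplete relactonisation and over-reduction are lesser concerns. Complete reduction to the 1,4-diol is no way out, because it would make C2 and C5 equivalent.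
- **Fallback.** Auxiliary removal and reduction are separated, and base is avoided.
  - Starting from 17, dilute acid (1 M HCl, aqueous dioxane, 50 °C) hydrolyses the acetal. This gives (3R,4R)-3-(4-benzyloxy-3-methoxybenzyl)-4-(3-benzyloxy-4-methoxybenzyl)-5-hydroxydihydrofuran-2(3H)-one F8.
  - NaBH4 in THF/EtOH at 0 °C without added alkali reduces the open aldehyde form to sodium (2R,3R)-2-(4-benzyloxy-3-methoxybenzyl)-3-(3-benzyloxy-4-methoxybenzyl)-4-hydroxybutanoate F9.
  - Acidification closes the ring and rejoins the route at 20.
- **Precaution.** The acid must stay dilute to avoid Friedel–Crafts closure of the C3 arene onto C5.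

**Step 2.**
- **What may go wrong.** Enrichment of the (5R) epimer by crystallisation may be insufficient. Every trace of the other epimer would be carried into the mirror-image ring series.
- **Fallback.** The stereochemical purification is moved behind the key step.
  - Starting from mixture 5 (or incompletely enriched 6), step 8 is run as described.
  - The (5S) component passes through the lithium enolate of the (4S,5S) adduct F10.
  - F10 gives (3S,4S,5S)-3-(4-benzyloxy-3-methoxybenzyl)-4-[2-(3-benzyloxy-4-methoxyphenyl)-1,3-dithian-2-yl]-5-(l-menthyloxy)dihydrofuran-2(3H)-one F11.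
  - F11 still carries the same l-menthyl group and is therefore a diastereomer of 16. Chromatography and crystallisation at this stage rejoin the route at 16.
- **Cost.** Part of 9 and 13 is lost.

**Step 11.**
- **What may go wrong.** Traces of sulfur or nickel carried over from step 9 may deactivate the palladium surface, so that the hydrogenolysis stalls.
- **Fallback.** A metal-free Lewis-acid cleavage is used. Starting from 20, BCl3 with pentamethylbenzene as cation scavenger in CH2Cl2 at −78 °C removes aryl benzyl ethers in preference to aryl methyl ethers and leads directly to 21. No compound outside the list is formed on this way (line F0).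

## Further compounds

F1 | step 8 | (4R,5R)-4-[2-(3-benzyloxy-4-methoxyphenyl)-1,3-dithian-2-yl]-5-(l-menthyloxy)dihydrofuran-2(3H)-one | COc1ccc(cc1OCc1ccccc1)C1(SCCCS1)[C@H]1[C@H](O[C@@H]2C[C@H](C)CC[C@H]2C(C)C)OC(=O)C1
F2 | step 8 | (4R,5R)-4-(3-benzyloxy-4-methoxybenzyl)-5-(l-menthyloxy)dihydrofuran-2(3H)-one | COc1ccc(cc1OCc1ccccc1)C[C@H]1[C@H](O[C@@H]2C[C@H](C)CC[C@H]2C(C)C)OC(=O)C1
F3 | step 8 | lithium enolate of F2 | COc1ccc(cc1OCc1ccccc1)C[C@H]1[C@H](O[C@@H]2C[C@H](C)CC[C@H]2C(C)C)OC(O[Li])=C1
F4 | step 9 | 2-benzyloxy-4-[bis(phenylsulfanyl)methyl]-1-methoxybenzene | COc1ccc(C(Sc2ccccc2)Sc2ccccc2)cc1OCc1ccccc1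
F5 | step 9 | lithio derivative of F4 | COc1ccc(cc1OCc1ccccc1)C([Li])(Sc1ccccc1)Sc1ccccc1
F6 | step 9 | lithium enolate of (4R,5R)-4-[(3-benzyloxy-4-methoxyphenyl)bis(phenylsulfanyl)methyl]-5-(l-menthyloxy)dihydrofuran-2(3H)-one | COc1ccc(cc1OCc1ccccc1)C(Sc1ccccc1)(Sc1ccccc1)[C@H]1[C@H](O[C@@H]2C[C@H](C)CC[C@H]2C(C)C)OC(O[Li])=C1
F7 | step 9 | (3R,4R,5R)-3-(4-benzyloxy-3-methoxybenzyl)-4-[(3-benzyloxy-4-methoxyphenyl)bis(phenylsulfanyl)methyl]-5-(l-menthyloxy)dihydrofuran-2(3H)-one | COc1ccc(cc1OCc1ccccc1)C(Sc1ccccc1)(Sc1ccccc1)[C@H]1[C@H](O[C@@H]2C[C@H](C)CC[C@H]2C(C)C)OC(=O)[C@@H]1Cc1ccc(OCc2ccccc2)c(OC)c1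
F8 | step 10 | (3R,4R)-3-(4-benzyloxy-3-methoxybenzyl)-4-(3-benzyloxy-4-methoxybenzyl)-5-hydroxydihydrofuran-2(3H)-one (C5 labile) | COc1ccc(cc1OCc1ccccc1)C[C@H]1C(O)OC(=O)[C@@H]1Cc1ccc(OCc2ccccc2)c(OC)c1
F9 | step 10 | sodium (2R,3R)-2-(4-benzyloxy-3-methoxybenzyl)-3-(3-benzyloxy-4-methoxybenzyl)-4-hydroxybutanoate | COc1ccc(C[C@@H](CO)[C@@H](Cc2ccc(OCc3ccccc3)c(OC)c2)C(=O)[O-])cc1OCc1ccccc1.[Na+]
F10 | step 2 | lithium enolate of (4S,5S)-4-[2-(3-benzyloxy-4-methoxyphenyl)-1,3-dithian-2-yl]-5-(l-menthyloxy)dihydrofuran-2(3H)-one | COc1ccc(cc1OCc1ccccc1)C1(SCCCS1)[C@@H]1[C@@H](O[C@@H]2C[C@H](C)CC[C@H]2C(C)C)OC(O[Li])=C1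
F11 | step 2 | (3S,4S,5S)-3-(4-benzyloxy-3-methoxybenzyl)-4-[2-(3-benzyloxy-4-methoxyphenyl)-1,3-dithian-2-yl]-5-(l-menthyloxy)dihydrofuran-2(3H)-one | COc1ccc(cc1OCc1ccccc1)C1(SCCCS1)[C@@H]1[C@@H](O[C@@H]2C[C@H](C)CC[C@H]2C(C)C)OC(=O)[C@H]1Cc1ccc(OCc2ccccc2)c(OC)c1
F0 | step 11 | none | none
A1 | alternative 1 | (R,E)-3-(4-benzyloxy-3-methoxybenzylidene)-4-(3-benzyloxy-4-methoxybenzyl)dihydrofuran-2(3H)-one | COc1ccc(C[C@H]2COC(=O)/C2=C/c2ccc(OCc3ccccc3)c(OC)c2)cc1OCc1ccccc1
A2 | alternative 1 | (R)-2-(3-benzyloxy-4-methoxybenzyl)-4-(4-benzyloxy-3-methoxyphenyl)but-3-yn-1-ol | COc1ccc(C[C@@H](CO)C#Cc2ccc(OCc3ccccc3)c(OC)c2)cc1OCc1ccccc1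
A3 | alternative 2 | (S)-3-[(2S,3R)-2-(4-benzyloxy-3-methoxybenzyl)-3-(3-benzyloxy-4-methoxybenzyl)-4-(isopropoxydimethylsilyl)butanoyl]-4-phenyloxazolidin-2-one | O=C1OC[C@H](c2ccccc2)N1C(=O)[C@@H](Cc2ccc(OCc3ccccc3)c(OC)c2)[C@H](C[Si](C)(C)OC(C)C)Cc1ccc(OC)c(OCc2ccccc2)c1
A4 | alternative 2 | (S,E)-3-[4-(3-benzyloxy-4-methoxyphenyl)but-2-enoyl]-4-phenyloxazolidin-2-one | O=C1OC[C@H](c2ccccc2)N1C(=O)/C=C/Cc1ccc(OC)c(OCc2ccccc2)c1
A5 | alternative 2 | (isopropoxydimethylsilyl)methylmagnesium chloride | CC(C)O[Si](C)(C)C[Mg]Cl
A6 | alternative 3 | methyl (3R,4R)-3-(4-benzyloxy-3-methoxybenzyl)-4-(3-benzyloxy-4-methoxybenzyl)-2-oxotetrahydrofuran-3-carboxylate | COc1ccc(C[C@H]2COC(=O)[C@@]2(Cc2ccc(OCc3ccccc3)c(OC)c2)C(=O)OC)cc1OCc1ccccc1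
A7 | alternative 3 | methyl (1S,5R)-2-oxo-3-oxabicyclo[3.1.0]hexane-1-carboxylate | COC(=O)[C@]12C[C@H]1COC2=O
A8 | alternative 3 | 3-benzyloxy-4-methoxyphenylmagnesium bromide | COc1ccc([Mg]Br)cc1OCc1ccccc1
A9 | alternative 3 | (R)-epichlorohydrin | ClC[C@H]1CO1
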